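(All runs are simulated for an exercise.)

Substrate goes slowly enough here that two late readings of a run give a decay constant, so we keep the books on substrate, in fractions of its charge. In every flask, reagent is fed steadily into substrate and initiator.

the same everywhere: substrate 0.25 M; initiator 14 mM

| charge | reagent | remark | time |
|---|---|---|---|
| autumn | 0.19 M (fed, over 6.0 min) | run made earlier; the fed solution adds 0.50 times the starting volume |  |
| dusk | 0.31 M (fed, over 6.0 min) | run made earlier; the fed solution adds 0.50 times the starting volume |  |
| ash | 0.500 M (fed, over 6.0 min) | the fed solution adds 0.50 times the starting volume | 15 min |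
| birch | 0.250 M (fed, over 6.0 min) | the fed solution adds 0.50 times the starting volume | 15 min |

| run | time / min | substrate / % | product / % |
|---|---|---|---|
| autumn | 1.33 | 89.7 | 1.1 |
| autumn | 2.50 | 82.9 | 2.2 |
| autumn | 4.00 | 73.0 | 3.8 |
| autumn | 5.00 | 67.1 | 6.1 |
| autumn | 6.00 | 62.2 | 9.2 |
| autumn | 8.00 | 53.4 | 12.7 |
| dusk | 0.500 | 96.0 | 0.7 |
| dusk | 1.33 | 90.5 | 0.9 |
| dusk | 2.50 | 81.1 | 2.0 |
| dusk | 4.00 | 71.2 | 6.9 |
| dusk | 6.00 | 58.0 | 12.7 |
| dusk | 8.00 | 45.7 | 19.6 |

(each reading ± 0.5 percentage points)

- part of the substrate that has reacted at the end, ash
- part of the substrate that has reacted at the end, birch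
- what raising the concentration of reagent from its lowest to its highest value here does to the part of the substrate that has reacted (changes below 5 percentage points count as none) (it rises / it falls / no change)

- amounts are per litre of the starting volume; all of the dose is in the solution fed
- the numbers in the tables scatter by 0.5 percentage points (one standard deviation)
- what has gone from substrate into another species counts as reacted, even if it can come back

The ledger closes with three entries. At 8.00 min, the autumn run holds 53.4% substrate, 12.7% product and 33.9% in neither, while the dusk run holds 45.7%, 19.6% and 34.7%. The third entry differs by 0.8 percentage points against a scatter of 0.5 points per reading, and of the 7.7 points more substrate gone in the dusk run than in the autumn run, 6.9 points stands as product.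

The two runs differ in their reagent charge, and their late readings part. We read a pseudo-first-order late constant, the fraction of substrate lost per minute between 6.00 min and 8.00 min: 0.0763 min⁻¹ in the autumn run and 0.119 min⁻¹ in the dusk run. Per equivalent of reagent over substrate, that is a rise of 0.0894 min⁻¹. This reagent gain, the growth of the late constant per equivalent charged, is what we carry.

Birch lies midway between the runs, so we put its substrate at 8.00 min at 49.6% and its constant at 0.0977 min⁻¹, which reckons to 25.0% left at the end. Ash lies beyond the runs, so our line for it is weaker: from 33.5% at 8.00 min with a constant of 0.187 min⁻¹ it reckons to 9.04% left at the end. We thus reckon 75.0% reacted in birch and 91.0% in ash.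

The forecast says 73% for birch and 86% for ash, lower than our figures. For the trend it says it rises, on the ground that “Higher reagent therefore pulls substrate down faster”.

The flasks give 71.5% for birch and 84.9% for ash, and for the trend it rises, by 13 points.

    initiator → 2 initiating radical (k = 0.0350 min⁻¹)
    substrate + second chain carrier → released group + first chain carrier (k = 18000 M⁻¹ s⁻¹)
    2 substrate → homo dimer (k = 0.150 M⁻¹ min⁻¹)
    2 second chain carrier → ended chains B (k = 5.00 × 10⁷ M⁻¹ s⁻¹)
    reagent + first chain carrier ⇌ product + second chain carrier (K = 1.60, k = 11000 M⁻¹ s⁻¹)
    2 first chain carrier → ended chains A (k = 1.50 × 10⁹ M⁻¹ s⁻¹)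
    substrate + released group ⇌ idle adduct, settled at all times (K = 4.10 M⁻¹)
    substrate + initiating radical → capped initiator + first chain carrier (k = 67000 M⁻¹ s⁻¹)

In ash at 6.94 min, the step of substrate with second chain carrier uses substrate 4.9 times as fast as the path to homo dimer. At 15.0 min it is 16 times as fast. The gain reckoned 25.0% substrate left in birch, which holds 28% at the end, and 9.04% in ash, which holds 15%. For the ash flask given 0.20 M of reagent, 0.800 equiv, the gain reckons 30.2%, and that flask holds 32%.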